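Everything rests on cutting the bond between the exocyclic ylidene carbon C1′ (attached to C5 of the butenolide ring) and the methyl-bearing stereocentre C2′. The last step relays an (S)-secondary pinacol boronate, which carries the whole furyl-diene chain, from boron to zinc to palladium and couples it with (Z)-5-(bromomethylene)-3-methylfuran-2(5H)-one. One operation joins both halves and completes the target, with retention at C2′ and at the C5=C1′ alkene. It exploits the O1–C5=C1′ enol-ester alkene in conjugation with the C2 carbonyl, which makes C1′ a stable yet activated vinylic bromide position. The boronate comes from a terminal alkene by enantioselective Markovnikov protoboration.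

Key step: step 9

Assumption: in step 6 the antipode of the chiral carbene ligand ANIPE (a C2-symmetric acenaphthoimidazol-2-ylidene with 2,6-bis(1-phenylethyl)aryl groups on nitrogen) is chosen so that boron enters on the face that gives the (S)-boronate; both antipodes are accessible.

Step 1
Reactants: 1 furan-3-ylmethanol
Product: 3 3-(chloromethyl)furan, via furan-3-ylmethyl mesylate 2 (not isolated)
Conditions: MsCl, LiCl, 2,4,6-collidine, DMF, 0 °C
Reagents that add atoms: lithium chloride [Li+].[Cl-]; methanesulfonyl chloride CS(=O)(=O)Cl (its atoms stay only in intermediate 2)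
Why: Mesylation followed by in-flask SN2 chloride exchange under buffered conditions should give the furfuryl-type chloride without acid-induced polymerisation of the furan.

Step 2
Reactants: 3 3-(chloromethyl)furan; 4 geranyl bromide, (2E)-1-bromo-3,7-dimethylocta-2,6-diene
Product: 6 dendrolasin, 3-[(3E)-4,8-dimethylnona-3,7-dien-1-yl]furan, via furan-3-ylmethylmagnesium chloride 5 (not isolated)
Conditions: Mg turnings, THF, 0 °C to rt; then 4, Li2CuCl4 (cat.), THF, 0 °C
Reagents that add atoms: magnesium [Mg] (its atom stays only in intermediate 5)
Why: In this Kochi-type copper-catalysed Grignard–allyl halide coupling the primary allylic bromide should be displaced at its α-carbon because the γ-carbon is fully substituted, so the E alkene is kept, and copper steers the ambident furylmethyl nucleophile to react through its CH2 carbon.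

Step 3
Reactants: 6 dendrolasin
Product: 7 neotorreyol, (2E,6E)-9-(furan-3-yl)-2,6-dimethylnona-2,6-dien-1-ol
Conditions: SeO2 (cat.), t-BuOOH, salicylic acid (cat.), CH2Cl2, 0 °C to rt
Reagents that add atoms: tert-butyl hydroperoxide CC(C)(C)OO
Why: The Riley allylic oxidation (ene reaction, then [2,3]-sigmatropic shift), run catalytically in SeO2, should prefer the terminal isopropylidene unit and hydroxylate its E methyl group, which fixes the second E-trisubstituted alkene.

Step 4
Reactants: 7 neotorreyol
Product: 9 3-[(3E,7E)-9-chloro-4,8-dimethylnona-3,7-dien-1-yl]furan, via allylic mesylate 8 (not isolated)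
Conditions: MsCl, LiCl, 2,4,6-collidine, DMF, 0 °C
Reagents that add atoms: lithium chloride [Li+].[Cl-]; methanesulfonyl chloride CS(=O)(=O)Cl (its atoms stay only in intermediate 8)
Why: Mesylation and direct SN2 chloride exchange at the primary allylic carbon should proceed without allylic transposition or E/Z scrambling and without acid that would harm the furan.

Step 5
Reactants: 9 allylic chloride; 10 but-3-en-1-ylmagnesium bromide
Product: 11 3-[(3E,7E)-4,8-dimethyltrideca-3,7,12-trien-1-yl]furan
Conditions: Li2CuCl4 (cat.), THF, −20 to 0 °C, excess 10 added quickly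
Reagents that add atoms: none
Why: A Kochi-type copper-catalysed sp3–sp3 coupling under conditions that favour a dialkylcuprate (THF, low temperature, excess Grignard reagent) should give α (SN2) substitution, which keeps the E geometry and installs the only monosubstituted alkene of the molecule.

Step 6
Reactants: 11 terminal alkene
Product: 12 (S)-2-[(6E,10E)-13-(furan-3-yl)-6,10-dimethyltrideca-6,10-dien-2-yl]-4,4,5,5-tetramethyl-1,3,2-dioxaborolane
Conditions: (ANIPE)CuCl (cat.), NaOt-Bu (cat.), B2pin2, MeOH, hexane, rt
Reagents that add atoms: bis(pinacolato)diboron CC1(C)OB(OC1(C)C)B1OC(C)(C)C(C)(C)O1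
Why: In this copper-catalysed enantioselective Markovnikov protoboration the bulky chiral carbene–copper boryl should add only to the monosubstituted alkene, with copper on the terminal carbon and boron on one face of C2′ (ligand control sets the S centre), and methanol then protonates the primary C–Cu bond.

Step 7
Reactants: 13 2-methyl-4-oxopentanoic acid (racemic)
Product: 14 3,5-dibromo-2-methyl-4-oxopentanoic acid (racemic mixture of diastereomers)
Conditions: Br2 (2 equiv), HBr (cat.), CHCl3, 0 °C to rt
Reagents that add atoms: bromine BrBr
Why: Acid-catalysed α-bromination of the ketone through its enols should place the first bromine at the more substituted C3 and the second at C5, because the first bromine retards renewed enolisation toward C3.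

Step 8
Reactants: 14 dibromo keto acid
Product: 16 (Z)-5-(bromomethylene)-3-methylfuran-2(5H)-one, via bromo enol lactone 15 (not isolated)
Conditions: P2O5, CH2Cl2, reflux; then Et3N (1 equiv), CH2Cl2, 0 °C
Reagents that add atoms: none
Why: Non-oxidising dehydrative enol-lactonisation should give the exocyclic bromo enol lactone with bromine turned away from C4, and E1cB loss of HBr (acidic C3–H, allylic C4–Br) then introduces the ring alkene and removes both stereocentres of 14.

Step 9
Reactants: 12 (S)-secondary boronate; 16 (Z)-bromomethylene butenolide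
Product: 19 (5Z)-5-[(2S,6E,10E)-13-(furan-3-yl)-2,6,10-trimethyltrideca-6,10-dien-1-ylidene]-3-methylfuran-2(5H)-one, via lithium tert-butyl boronate complex 17 (not isolated), via secondary alkylzinc acetate 18 (not isolated)
Conditions: t-BuLi (1.05 equiv), THF, −78 °C to rt; Zn(OAc)2, THF, rt; then 16, Pd(OAc)2 (cat.), CPhos, THF, rt
Reagents that add atoms: tert-butyllithium [Li]C(C)(C)C; zinc diacetate [Zn+2].CC(=O)[O-].CC(=O)[O-] (their atoms stay only in intermediates 17 and 18)
Why: t-BuLi adds to boron to give ate complex 17, whose secondary alkyl group passes to zinc by a closed front-side (SE2, retentive) transmetalation while the bulky tert-butyl group stays on boron; zerovalent palladium then inserts into the C–Br bond of 16 with retention of the Z geometry, 18 transmetalates to divalent palladium with retention, and reductive elimination forms the C1′–C2′ bond. The closest known reaction type is the stereoretentive Negishi coupling of configurationally stable chiral secondary alkylzinc reagents with alkenyl halides, fed here by the known boron-to-zinc relay of tert-butyllithium-activated pinacol boronates. No ring is closed. No new stereocentre is created: the S centre from step 6 is carried through three retentive events and the Z alkene is inherited from 16. The step needs branched rather than chain-walked product and attack at C–Br rather than at the lactone carbonyl; the first is secured by the bulky biaryl phosphine CPhos together with the electron-poor dienyl-lactone ligand on palladium, which speeds reductive elimination over β-hydride elimination, and the second by the low carbonyl reactivity of organozinc reagents. Any uncatalysed 1,6-addition–elimination of 18 to 16 would pass through an aromatic 2-furanolate and lead to the same Z product.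

Compound list
1 | furan-3-ylmethanol | OCc1ccoc1 | starting material
2 | furan-3-ylmethyl methanesulfonate | CS(=O)(=O)OCc1ccoc1 | intermediate
3 | 3-(chloromethyl)furan | ClCc1ccoc1 | intermediate
4 | geranyl bromide, (2E)-1-bromo-3,7-dimethylocta-2,6-diene | CC(C)=CCC/C(C)=C/CBr | starting material
5 | (furan-3-ylmethyl)magnesium chloride | Cl[Mg]Cc1ccoc1 | intermediate
6 | dendrolasin, 3-[(3E)-4,8-dimethylnona-3,7-dien-1-yl]furan | CC(C)=CCC/C(C)=C/CCc1ccoc1 | intermediate
7 | neotorreyol, (2E,6E)-9-(furan-3-yl)-2,6-dimethylnona-2,6-dien-1-ol | OC/C(C)=C/CC/C(C)=C/CCc1ccoc1 | intermediate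
8 | (2E,6E)-9-(furan-3-yl)-2,6-dimethylnona-2,6-dien-1-yl methanesulfonate | CS(=O)(=O)OC/C(C)=C/CC/C(C)=C/CCc1ccoc1 | intermediate
9 | 3-[(3E,7E)-9-chloro-4,8-dimethylnona-3,7-dien-1-yl]furan | ClC/C(C)=C/CC/C(C)=C/CCc1ccoc1 | intermediate
10 | but-3-en-1-ylmagnesium bromide | C=CCC[Mg]Br | starting material
11 | 3-[(3E,7E)-4,8-dimethyltrideca-3,7,12-trien-1-yl]furan | C=CCCC/C(C)=C/CC/C(C)=C/CCc1ccoc1 | intermediate
12 | (S)-2-[(6E,10E)-13-(furan-3-yl)-6,10-dimethyltrideca-6,10-dien-2-yl]-4,4,5,5-tetramethyl-1,3,2-dioxaborolane | CC1(C)OB(OC1(C)C)[C@@H](C)CCC/C(C)=C/CC/C(C)=C/CCc1ccoc1 | intermediate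
13 | 2-methyl-4-oxopentanoic acid (racemic) | CC(=O)CC(C)C(=O)O | starting material
14 | 3,5-dibromo-2-methyl-4-oxopentanoic acid (racemic, mixture of diastereomers) | OC(=O)C(C)C(Br)C(=O)CBr | intermediate
15 | (5Z)-4-bromo-5-(bromomethylene)-3-methyldihydrofuran-2(3H)-one (racemic, mixture of diastereomers) | CC1C(Br)/C(=C/Br)OC1=O | intermediate
16 | (Z)-5-(bromomethylene)-3-methylfuran-2(5H)-one | CC1=C/C(=C/Br)OC1=O | intermediate
17 | lithium (S)-tert-butyl(sec-alkyl)pinacolatoborate, the ate complex of 12 with t-BuLi | [Li+].CC(C)(C)[B-]1(OC(C)(C)C(C)(C)O1)[C@@H](C)CCC/C(C)=C/CC/C(C)=C/CCc1ccoc1 | intermediate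
18 | (S)-[(6E,10E)-13-(furan-3-yl)-6,10-dimethyltrideca-6,10-dien-2-yl]zinc acetate | CC(=O)O[Zn][C@@H](C)CCC/C(C)=C/CC/C(C)=C/CCc1ccoc1 | intermediate
19 | (5Z)-5-[(2S,6E,10E)-13-(furan-3-yl)-2,6,10-trimethyltrideca-6,10-dien-1-ylidene]-3-methylfuran-2(5H)-one | CC1=C/C(=C/[C@@H](C)CCC/C(C)=C/CC/C(C)=C/CCc2ccoc2)OC1=O | target

Total step count: 9. Longest linear sequence: 7 (steps 1 to 6 and step 9).

Steps most likely to fail

Step 9. The hindered secondary alkyl group may pass from boron to zinc slowly or with incomplete retention. β-Hydride elimination and reinsertion on palladium may move the metal along the chain. The electrophile may also be lost by oligomerisation. The fallback sets out from 12 and comes back at 19. It makes the same C1′–C2′ bond without a transition metal, by a 1,2-metalate shift, and builds the lactone ring afterwards.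
- Boronate 12 is combined with α-lithiated vinyl N,N-diisopropylcarbamate. Iodine, then NaOMe, trigger migration and anti elimination (Zweifel olefination) with retention at C2′. This gives (3S,7E,11E)-14-(furan-3-yl)-3,7,11-trimethyltetradeca-1,7,11-trien-2-yl N,N-diisopropylcarbamate F1.
- Base-induced 1,2-elimination with LDA gives the terminal alkyne 3-[(3E,7E,12S)-4,8,12-trimethyltetradeca-3,7-dien-13-yn-1-yl]furan F2.
- In parallel, propargyl alcohol is carbomagnesiated (MeMgBr, CuI) and quenched with iodine to give (Z)-3-iodo-2-methylprop-2-en-1-ol F3.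
- Jones oxidation (CrO3, H2SO4, acetone) then gives (Z)-3-iodo-2-methylacrylic acid F4.
- Sonogashira coupling of F2 with F4 (Pd(PPh3)4, CuI, Et3N, MeCN) is followed in the same flask by anti 5-exo-dig lactonisation. This should deliver the Z-ylidene butenolide 19.

Step 6. Boron may be delivered to the terminal carbon. Facial discrimination between a methyl group and an unbranched chain may also be too weak. The fallback sets out from 9 and comes back at 12. It replaces catalyst control by a reagent-controlled homologation.
- Vinylmagnesium bromide with Li2CuCl4 (cat.) converts 9 into 3-[(3E,7E)-4,8-dimethylundeca-3,7,10-trien-1-yl]furan F5.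
- Hydroboration of the monosubstituted alkene with pinacolborane ([Ir(cod)Cl]2, dppe) gives the primary boronate 2-[(4E,8E)-11-(furan-3-yl)-4,8-dimethylundeca-4,8-dien-1-yl]-4,4,5,5-tetramethyl-1,3,2-dioxaborolane F6.
- Ethyl 2,4,6-triisopropylbenzoate is lithiated with s-BuLi and (+)-sparteine. The (R)-configured carbenoid adds to boron with retention, and the chain migrates with inversion at the carbenoid carbon (Matteson-type lithiation–borylation). This gives 12.

Step 8. Dehydration may run toward the ring instead of toward the CH2Br group. Bromine may migrate, or the material may polymerise in the dehydrating medium. The fallback sets out from 13 and comes back at 16. It closes the ring first and brings bromine in by addition–elimination.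
- Distillation of 13 from catalytic H3PO4 gives 3,5-dimethylfuran-2(3H)-one F7.
- Bromine adds to the enol alkene to give 4,5-dibromo-3,5-dimethyldihydrofuran-2(3H)-one F8.
- Et3N removes two equivalents of HBr to give 3-methyl-5-methylenefuran-2(5H)-one F9.
- A second bromine addition gives 5-bromo-5-(bromomethyl)-3-methylfuran-2(5H)-one F10.
- Et3N-induced dehydrobromination should lead to the more stable Z bromide 16.

Further compounds
F1 | step 9 | (3S,7E,11E)-14-(furan-3-yl)-3,7,11-trimethyltetradeca-1,7,11-trien-2-yl N,N-diisopropylcarbamate | C=C(OC(=O)N(C(C)C)C(C)C)[C@@H](C)CCC/C(C)=C/CC/C(C)=C/CCc1ccoc1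
F2 | step 9 | 3-[(3E,7E,12S)-4,8,12-trimethyltetradeca-3,7-dien-13-yn-1-yl]furan | C#C[C@@H](C)CCC/C(C)=C/CC/C(C)=C/CCc1ccoc1
F3 | step 9 | (Z)-3-iodo-2-methylprop-2-en-1-ol | OC/C(C)=C\I
F4 | step 9 | (Z)-3-iodo-2-methylacrylic acid | OC(=O)/C(C)=C\I
F5 | step 6 | 3-[(3E,7E)-4,8-dimethylundeca-3,7,10-trien-1-yl]furan | C=CC/C(C)=C/CC/C(C)=C/CCc1ccoc1
F6 | step 6 | 2-[(4E,8E)-11-(furan-3-yl)-4,8-dimethylundeca-4,8-dien-1-yl]-4,4,5,5-tetramethyl-1,3,2-dioxaborolane | CC1(C)OB(CCC/C(C)=C/CC/C(C)=C/CCc2ccoc2)OC1(C)C
F7 | step 8 | 3,5-dimethylfuran-2(3H)-one | CC1C=C(C)OC1=O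
F8 | step 8 | 4,5-dibromo-3,5-dimethyldihydrofuran-2(3H)-one | CC1C(Br)C(C)(Br)OC1=O
F9 | step 8 | 3-methyl-5-methylenefuran-2(5H)-one | CC1=CC(=C)OC1=O
F10 | step 8 | 5-bromo-5-(bromomethyl)-3-methylfuran-2(5H)-one | CC1=CC(Br)(CBr)OC1=O
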